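## Retrosynthetic overview

1. Shimalactone B ⇒ bicyclo[4.2.0]octadiene carbaldehyde + an (E)-but-2-en-2-yl zinc reagent; a catalyst-controlled addition sets the carbinol centre last.
2. Bicyclo[4.2.0]octadiene ⇒ open (E,Z,Z,E)-tetraenal by an 8π–6π electrocyclisation cascade whose helical sense is fixed by a chiral oxazaborolidinium Lewis acid (proposed new step; sets the four core stereocentres).
3. Tetraenal ⇒ Stille–Liebeskind coupling of a west (Z)-stannyl dienal with an east (Z)-alkenyl iodide that already carries the oxabicycle.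
4. Oxabicyclo[2.2.1]heptane ⇒ acid-triggered allyl-cation C-alkylation of a β-keto-δ-lactone; the lactone ⇒ Evans anti-aldol, then Dieckmann closure.
5. Ring order: δ-lactone → cyclopentanone bridge (oxabicycle) → cyclooctatriene → cyclohexadiene/cyclobutane.

Assumption: atom labels such as C-5 or C-22 give the position of the atom in the target SMILES string, counting every non-hydrogen atom from the left.
Assumption: compounds 1, 2, 4 and 14 and all reagents are bought, and tetraenal 21 closes only slowly at or below 0 °C because its formyl-bearing terminus carries an inward-pointing methyl group.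

## Route

Step 1
Reactants: 1 methacrolein; 2 2-(triphenylphosphoranylidene)propanal
Product: 3 (2E)-2,4-dimethylpenta-2,4-dienal
Conditions: 1 (3 equiv), PhMe, 80 °C, sealed tube; distillation
Reagents that add atoms: none
Why: Wittig olefination with the formyl-stabilised ylide gives the E-enal, and the excess of the more electrophilic aldehyde 1 suppresses a second homologation.

Step 2
Reactants: 3 (2E)-2,4-dimethylpenta-2,4-dienal; 4 (4S)-4-benzyl-3-propanoyl-1,3-oxazolidin-2-one
Product: 6 (4S)-4-benzyl-3-[(2R,3S,4E)-3-hydroxy-2,4,6-trimethylhepta-4,6-dienoyl]-1,3-oxazolidin-2-one, via silyl ether 5 (not isolated)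
Conditions: MgCl2 (0.2 equiv), Et3N (2 equiv), Me3SiCl (1.5 equiv), EtOAc, 23 °C; then MeOH, PPTS (cat.), 0 °C
Reagents that add atoms: chlorotrimethylsilane C[Si](C)(C)Cl (its silyl group sits in 5 only)
Why: Evans magnesium-halide-catalysed direct anti-aldol reaction, in which the chelated Z-enolate adds to the enal through a boat transition state on the face away from the benzyl group and so sets C-32 (R) and C-24 (S), while silylation of the aldolate turns the catalyst over.

Step 3
Reactants: 6 (4S)-4-benzyl-3-[(2R,3S,4E)-3-hydroxy-2,4,6-trimethylhepta-4,6-dienoyl]-1,3-oxazolidin-2-one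
Product: 7 (4S)-4-benzyl-3-[(2R,3S,4E)-2,4,6-trimethyl-3-(propanoyloxy)hepta-4,6-dienoyl]-1,3-oxazolidin-2-one
Conditions: (EtCO)2O (1.5 equiv), Et3N (2 equiv), DMAP (0.1 equiv), CH2Cl2, 0 °C → rt
Reagents that add atoms: propanoic anhydride CCC(=O)OC(=O)CC
Why: DMAP-catalysed O-acylation of the secondary alcohol under non-ionising conditions touches no stereocentre.

Step 4
Reactants: 7 (4S)-4-benzyl-3-[(2R,3S,4E)-2,4,6-trimethyl-3-(propanoyloxy)hepta-4,6-dienoyl]-1,3-oxazolidin-2-one
Product: 8 (5R,6S)-4-hydroxy-3,5-dimethyl-6-[(2E)-4-methylpenta-2,4-dien-2-yl]-5,6-dihydro-2H-pyran-2-one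
Conditions: KN(SiMe3)2 (2.5 equiv), THF, −78 °C; AcOH
Reagents that add atoms: none
Why: Dieckmann-type intramolecular Claisen condensation in which the propanoate enolate attacks the exocyclic imide carbonyl, the oxazolidinone is expelled and the product is held as its stabilised enolate, so C-32 and C-24 are kept.

Step 5
Reactants: 8 (5R,6S)-4-hydroxy-3,5-dimethyl-6-[(2E)-4-methylpenta-2,4-dien-2-yl]-5,6-dihydro-2H-pyran-2-one
Product: 9 (1S,4S,6R,7S)-4,6,7-trimethyl-7-(2-methylprop-1-en-1-yl)-2-oxabicyclo[2.2.1]heptane-3,5-dione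
Conditions: CF3CO2H (3 equiv), CH2Cl2, 0 °C → rt
Reagents that add atoms: none
Why: Protonation of the terminal methylene gives a bis-tertiary allyl cation that is captured at C-22 by the enol carbon C-28 (intramolecular cation–enol C-alkylation, with O-alkylation reversible under the acid), and the E-allyl cation closes through the rotamer that puts its methyl group next to the ring oxygen and its slim C–H edge next to the methyl-bearing C-32, which sets C-22 and C-28 with the alkenyl arm over the ketone bridge.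

Step 6
Reactants: 9 (1S,4S,6R,7S)-4,6,7-trimethyl-7-(2-methylprop-1-en-1-yl)-2-oxabicyclo[2.2.1]heptane-3,5-dione
Product: 11 (2E)-2-methyl-3-[(1S,4S,6R,7S)-4,6,7-trimethyl-3,5-dioxo-2-oxabicyclo[2.2.1]heptan-7-yl]prop-2-enal, via allylic alcohol 10 (not isolated)
Conditions: SeO2 (1.5 equiv), 1,4-dioxane, 70 °C
Reagents that add atoms: selenium dioxide O=[Se]=O
Why: Selenium dioxide allylic oxidation (ene reaction, then [2,3]-shift) attacks the methyl group trans to the C-21 substituent and carries the allylic alcohol on to the E-enal, while the ketone is spared because its only α-hydrogen is a hindered methine.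

Step 7
Reactants: 11 (2E)-2-methyl-3-[(1S,4S,6R,7S)-4,6,7-trimethyl-3,5-dioxo-2-oxabicyclo[2.2.1]heptan-7-yl]prop-2-enal; 2 2-(triphenylphosphoranylidene)propanal
Product: 12 (2E,4E)-2,4-dimethyl-5-[(1S,4S,6R,7S)-4,6,7-trimethyl-3,5-dioxo-2-oxabicyclo[2.2.1]heptan-7-yl]penta-2,4-dienal
Conditions: 2 (1.5 equiv), PhMe, 90 °C
Reagents that add atoms: none
Why: Wittig olefination with the stabilised ylide is E-selective and reacts only at the aldehyde, the ketone being flanked by a quaternary and a tertiary carbon.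

Step 8
Reactants: 12 (2E,4E)-2,4-dimethyl-5-[(1S,4S,6R,7S)-4,6,7-trimethyl-3,5-dioxo-2-oxabicyclo[2.2.1]heptan-7-yl]penta-2,4-dienal
Product: 13 (1S,4S,6R,7S)-7-[(1E,3E,5Z)-6-iodo-2,4-dimethylhepta-1,3,5-trien-1-yl]-4,6,7-trimethyl-2-oxabicyclo[2.2.1]heptane-3,5-dione
Conditions: [Ph3PEt]I (1.6 equiv), n-BuLi (1.6 equiv), THF, rt; I2 (1.6 equiv), −78 °C; NaN(SiMe3)2 (1.5 equiv), −20 °C; then 12, −78 → −20 °C
Reagents that add atoms: ethyltriphenylphosphonium iodide CC[P+](c1ccccc1)(c1ccccc1)c1ccccc1.[I-]; iodine [I][I]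
Why: Zhao olefination (Wittig reaction of the α-iodoethylidene ylide) adds to the aldehyde only and gives the Z-iodoalkene with iodine cis to the chain, as needed for the later Z-alkene at C-13.

Step 9
Reactants: 14 prop-2-yn-1-ol
Product: 15 (2Z)-3-iodo-2-methylprop-2-en-1-ol
Conditions: MeMgBr (3 equiv), CuI (0.1 equiv), THF, −10 °C → rt; I2 (1.2 equiv), −10 °C; 1 M HCl
Reagents that add atoms: methylmagnesium bromide C[Mg]Br; iodine [I][I]
Why: Copper-catalysed anti-carbomagnesiation of the propargylic magnesium alkoxide (methyl to the internal carbon, magnesium to the terminal carbon within a five-membered chelate) followed by iodinolysis with retention gives the Z-iodide.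

Step 10
Reactants: 15 (2Z)-3-iodo-2-methylprop-2-en-1-ol
Product: 17 ethyl (2E,4Z)-5-iodo-2,4-dimethylpenta-2,4-dienoate, via iodoenal 16 (not isolated)
Conditions: MnO2 (15 equiv), Ph3P=C(Me)CO2Et (1.3 equiv), CH2Cl2, rt
Reagents that add atoms: ethyl 2-(triphenylphosphoranylidene)propanoate CCOC(=O)C(C)=P(c1ccccc1)(c1ccccc1)c1ccccc1
Why: In situ oxidation–Wittig sequence in which MnO2 makes the configurationally labile enal and the stabilised ylide traps it at once with E-selectivity.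

Step 11
Reactants: 17 ethyl (2E,4Z)-5-iodo-2,4-dimethylpenta-2,4-dienoate
Product: 18 (2E,4Z)-5-iodo-2,4-dimethylpenta-2,4-dien-1-ol
Conditions: i-Bu2AlH (2.5 equiv), CH2Cl2, −78 °C; aq. KNaC4H4O6
Reagents that add atoms: none
Why: 1,2-Reduction of the dienoate by the aluminium hydride at low temperature leaves the iodoalkene and both double-bond geometries intact.

Step 12
Reactants: 18 (2E,4Z)-5-iodo-2,4-dimethylpenta-2,4-dien-1-ol
Product: 19 (2E,4Z)-5-iodo-2,4-dimethylpenta-2,4-dienal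
Conditions: MnO2 (15 equiv), CH2Cl2, rt
Reagents that add atoms: none
Why: Allylic oxidation on MnO2 under neutral conditions gives the dienal without Z to E drift.

Step 13
Reactants: 19 (2E,4Z)-5-iodo-2,4-dimethylpenta-2,4-dienal
Product: 20 (2E,4Z)-2,4-dimethyl-5-(trimethylstannyl)penta-2,4-dienal
Conditions: Me3SnSnMe3 (1.5 equiv), Pd(PPh3)4 (5 mol%), THF, 60 °C
Reagents that add atoms: hexamethylditin C[Sn](C)(C)[Sn](C)(C)C
Why: Palladium-catalysed iodine–tin exchange (oxidative addition, transmetalation with the distannane, reductive elimination) proceeds with retention of the Z geometry and tolerates the aldehyde.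

Step 14
Reactants: 13 (1S,4S,6R,7S)-7-[(1E,3E,5Z)-6-iodo-2,4-dimethylhepta-1,3,5-trien-1-yl]-4,6,7-trimethyl-2-oxabicyclo[2.2.1]heptane-3,5-dione; 20 (2E,4Z)-2,4-dimethyl-5-(trimethylstannyl)penta-2,4-dienal
Product: 21 (2E,4Z,6Z,8E,10E)-2,4,6,8,10-pentamethyl-11-[(1S,4S,6R,7S)-4,6,7-trimethyl-3,5-dioxo-2-oxabicyclo[2.2.1]heptan-7-yl]undeca-2,4,6,8,10-pentaenal
Conditions: 20 (1.3 equiv), Pd(PPh3)4 (5 mol%), CuO2C(C4H3S) (1.5 equiv), NMP, 0 °C, 1 h; silica filtration at −20 °C
Reagents that add atoms: none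
Why: Copper-assisted Stille (Stille–Liebeskind) coupling joins C-12 to C-13 with retention at both Z-alkenes at 0 °C, so the tetraenal can be filtered cold and used at once.

Step 15
Reactants: 21 (2E,4Z,6Z,8E,10E)-2,4,6,8,10-pentamethyl-11-[(1S,4S,6R,7S)-4,6,7-trimethyl-3,5-dioxo-2-oxabicyclo[2.2.1]heptan-7-yl]undeca-2,4,6,8,10-pentaenal
Product: 23 (1S,6R,7S,8S)-1,3,5,7-tetramethyl-8-{(1E)-1-[(1S,4S,6R,7S)-4,6,7-trimethyl-3,5-dioxo-2-oxabicyclo[2.2.1]heptan-7-yl]prop-1-en-2-yl}bicyclo[4.2.0]octa-2,4-diene-7-carbaldehyde, via cyclooctatriene 22 (not isolated)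
Conditions: (S)-tetrahydro-3,3-diphenyl-1-(2-methylphenyl)-1H,3H-pyrrolo[1,2-c][1,3,2]oxazaborole (25 mol%), HN(SO2CF3)2 (20 mol%), CH2Cl2, −78 → −40 °C; Et3N; then 35 °C
Reagents that add atoms: none
Why: Proposed new method: a chiral-Lewis-acid-catalysed, face-selective 8π electrocyclisation in which the N-protonated oxazaborolidine binds the 2-methyl-enal terminus of 21 (B–O coordination plus the formyl C–H···O contact, s-trans enal) and polarises the pentaenal towards an oxido-nonatetraenyl-cation-like species, so that the conrotatory union of the enolate-like C-7 and the cationic terminus C-18 runs at −40 °C where the thermal background is negligible, while the catalyst aryl group stacked on one face of C-7=C-9 leaves only the Re face of C-7 open and so fixes the helical sense (C-7 and C-18; formyl trans to the C-18 alkenyl group by conrotation of the E,Z,Z,E tetraene), after which warming lets cyclooctatriene 22 undergo the usual reversible disrotatory 6π closure to the cis-fused isomer that keeps the C-16 methyl trans to the C-18 alkenyl group (C-9 and C-16); the closest known reaction types are the oxazaborolidinium-catalysed Diels–Alder reaction of 2-substituted enals, Lewis-acid-catalysed 6π electrocyclisation of acyl trienes and the catalytic asymmetric Nazarov cyclisation, whereas catalyst control of an 8π closure has not been shown.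

Step 16
Reactants: 23 (1S,6R,7S,8S)-1,3,5,7-tetramethyl-8-{(1E)-1-[(1S,4S,6R,7S)-4,6,7-trimethyl-3,5-dioxo-2-oxabicyclo[2.2.1]heptan-7-yl]prop-1-en-2-yl}bicyclo[4.2.0]octa-2,4-diene-7-carbaldehyde
Product: 24 shimalactone B
Conditions: but-2-yne (2.5 equiv), HB(C6H11)2 (2.2 equiv), PhMe, 0 °C → rt; Me2Zn (2.2 equiv), −78 °C; (2R)-(+)-3-exo-morpholinoisoborneol (15 mol%), then 23, −10 °C → rt; aq. NH4Cl
Reagents that add atoms: but-2-yne CC#CC
Why: Catalytic asymmetric alkenylzinc addition (syn-hydroboration, boron-to-zinc exchange, amino-alcohol catalysis) in which the (+)-ligand, the antipode of the Si-face-selective (−)-ligand, delivers the alkenyl group to the Re face of the aldehyde and sets C-5 (R), the syn-hydroboration fixes the E-butenyl geometry, and the zinc reagent leaves the hindered ketone and the lactone alone.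

## Compound list

1 | methacrolein (2-methylprop-2-enal) | C=C(C)C=O | starting material
2 | 2-(triphenylphosphoranylidene)propanal | CC(C=O)=P(c1ccccc1)(c1ccccc1)c1ccccc1 | starting material
3 | (2E)-2,4-dimethylpenta-2,4-dienal | O=C/C(C)=C/C(C)=C | intermediate
4 | (4S)-4-benzyl-3-propanoyl-1,3-oxazolidin-2-one | CCC(=O)N1[C@@H](Cc2ccccc2)COC1=O | starting material
5 | (4S)-4-benzyl-3-[(2R,3S,4E)-2,4,6-trimethyl-3-(trimethylsilyloxy)hepta-4,6-dienoyl]-1,3-oxazolidin-2-one | O=C(N1[C@@H](Cc2ccccc2)COC1=O)[C@H](C)[C@H](O[Si](C)(C)C)/C(C)=C/C(C)=C | intermediate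
6 | (4S)-4-benzyl-3-[(2R,3S,4E)-3-hydroxy-2,4,6-trimethylhepta-4,6-dienoyl]-1,3-oxazolidin-2-one | O=C(N1[C@@H](Cc2ccccc2)COC1=O)[C@H](C)[C@H](O)/C(C)=C/C(C)=C | intermediate
7 | (4S)-4-benzyl-3-[(2R,3S,4E)-2,4,6-trimethyl-3-(propanoyloxy)hepta-4,6-dienoyl]-1,3-oxazolidin-2-one | O=C(N1[C@@H](Cc2ccccc2)COC1=O)[C@H](C)[C@H](OC(=O)CC)/C(C)=C/C(C)=C | intermediate
8 | (5R,6S)-4-hydroxy-3,5-dimethyl-6-[(2E)-4-methylpenta-2,4-dien-2-yl]-5,6-dihydro-2H-pyran-2-one (enol form of the β-keto-δ-lactone) | O=C1O[C@H](/C(C)=C/C(C)=C)[C@@H](C)C(O)=C1C | intermediate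
9 | (1S,4S,6R,7S)-4,6,7-trimethyl-7-(2-methylprop-1-en-1-yl)-2-oxabicyclo[2.2.1]heptane-3,5-dione | CC(C)=C[C@]1(C)[C@H]2OC(=O)[C@]1(C)C(=O)[C@@H]2C | intermediate
10 | (1S,4S,6R,7S)-7-[(1E)-3-hydroxy-2-methylprop-1-en-1-yl]-4,6,7-trimethyl-2-oxabicyclo[2.2.1]heptane-3,5-dione | OC/C(C)=C/[C@]1(C)[C@H]2OC(=O)[C@]1(C)C(=O)[C@@H]2C | intermediate
11 | (2E)-2-methyl-3-[(1S,4S,6R,7S)-4,6,7-trimethyl-3,5-dioxo-2-oxabicyclo[2.2.1]heptan-7-yl]prop-2-enal | O=C/C(C)=C/[C@]1(C)[C@H]2OC(=O)[C@]1(C)C(=O)[C@@H]2C | intermediate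
12 | (2E,4E)-2,4-dimethyl-5-[(1S,4S,6R,7S)-4,6,7-trimethyl-3,5-dioxo-2-oxabicyclo[2.2.1]heptan-7-yl]penta-2,4-dienal | O=C/C(C)=C/C(C)=C/[C@]1(C)[C@H]2OC(=O)[C@]1(C)C(=O)[C@@H]2C | intermediate
13 | (1S,4S,6R,7S)-7-[(1E,3E,5Z)-6-iodo-2,4-dimethylhepta-1,3,5-trien-1-yl]-4,6,7-trimethyl-2-oxabicyclo[2.2.1]heptane-3,5-dione | C/C(I)=C/C(C)=C/C(C)=C/[C@]1(C)[C@H]2OC(=O)[C@]1(C)C(=O)[C@@H]2C | intermediate
14 | prop-2-yn-1-ol | C#CCO | starting material
15 | (2Z)-3-iodo-2-methylprop-2-en-1-ol | OC/C(C)=C\I | intermediate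
16 | (2Z)-3-iodo-2-methylprop-2-enal | O=C/C(C)=C\I | intermediate
17 | ethyl (2E,4Z)-5-iodo-2,4-dimethylpenta-2,4-dienoate | CCOC(=O)/C(C)=C/C(C)=C\I | intermediate
18 | (2E,4Z)-5-iodo-2,4-dimethylpenta-2,4-dien-1-ol | OC/C(C)=C/C(C)=C\I | intermediate
19 | (2E,4Z)-5-iodo-2,4-dimethylpenta-2,4-dienal | O=C/C(C)=C/C(C)=C\I | intermediate
20 | (2E,4Z)-2,4-dimethyl-5-(trimethylstannyl)penta-2,4-dienal | O=C/C(C)=C/C(C)=C\[Sn](C)(C)C | intermediate
21 | (2E,4Z,6Z,8E,10E)-2,4,6,8,10-pentamethyl-11-[(1S,4S,6R,7S)-4,6,7-trimethyl-3,5-dioxo-2-oxabicyclo[2.2.1]heptan-7-yl]undeca-2,4,6,8,10-pentaenal | O=C/C(C)=C/C(C)=C\C(C)=C/C(C)=C/C(C)=C/[C@]1(C)[C@H]2OC(=O)[C@]1(C)C(=O)[C@@H]2C | intermediate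
22 | 1,3,5,7-tetramethyl-8-{(1E)-1-[(1S,4S,6R,7S)-4,6,7-trimethyl-3,5-dioxo-2-oxabicyclo[2.2.1]heptan-7-yl]prop-1-en-2-yl}cycloocta-2,4,6-triene-1-carbaldehyde, formyl group trans to the 8-alkenyl group, ring carbons C-7 and C-18 configured as in 23 | O=C[C@@]1(C)/C=C(C)\C=C(C)/C=C(C)\[C@@H]1/C(C)=C/[C@]1(C)[C@H]2OC(=O)[C@]1(C)C(=O)[C@@H]2C | intermediate
23 | (1S,6R,7S,8S)-1,3,5,7-tetramethyl-8-{(1E)-1-[(1S,4S,6R,7S)-4,6,7-trimethyl-3,5-dioxo-2-oxabicyclo[2.2.1]heptan-7-yl]prop-1-en-2-yl}bicyclo[4.2.0]octa-2,4-diene-7-carbaldehyde (cis-fused; formyl trans to the 8-alkenyl group; 8-alkenyl trans to the 1-methyl group) | O=C[C@@]1(C)[C@@H]2C(C)=CC(C)=C[C@]2(C)[C@@H]1/C(C)=C/[C@]1(C)[C@H]2OC(=O)[C@]1(C)C(=O)[C@@H]2C | intermediate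
24 | shimalactone B, (1S,4S,6R,7S)-7-[(1E)-2-{(1S,6R,7S,8S)-7-[(1R,2E)-1-hydroxy-2-methylbut-2-en-1-yl]-1,3,5,7-tetramethylbicyclo[4.2.0]octa-2,4-dien-8-yl}prop-1-en-1-yl]-4,6,7-trimethyl-2-oxabicyclo[2.2.1]heptane-3,5-dione | C/C=C(\C)[C@@H](O)[C@@]1(C)[C@@H]2C(C)=CC(C)=C[C@]2(C)[C@@H]1/C(C)=C/[C@]1(C)[C@H]2OC(=O)[C@]1(C)C(=O)[C@@H]2C | target

## Count, sequence and risks

Total step count: 16. Longest linear sequence: 11 steps (steps 1 to 8, then 14, 15 and 16, from methacrolein).

**Step 5 (cationic closure of the oxabicycle).** The enol oxygen may capture the allyl cation instead of C-28, or the wrong face of C-22 may react. The fallback sets out from 8. Silylation (t-BuMe2SiOTf, 2,6-lutidine, CH2Cl2, −78 °C) gives the silyl enol ether (5R,6S)-4-{[tert-butyl(dimethyl)silyl]oxy}-3,5-dimethyl-6-[(2E)-4-methylpenta-2,4-dien-2-yl]-5,6-dihydro-2H-pyran-2-one F1, in which the enol oxygen is blocked. Treatment with CF3CO2H (1.5 equiv) in CH2Cl2 at −40 °C then generates the same allyl cation, which can only be taken up by the enol-ether carbon in a Mukaiyama-type alkylation with loss of the silyl group. The fallback comes back to the route at 9.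

**Step 15 (the proposed new step).** The Lewis acid may not accelerate the closure enough, may isomerise a Z-alkene or open a six-ring closure path, or may give poor face selectivity. The facial sense rests on the accepted binding model for 2-substituted enals, and the antipodal catalyst would give the other helix. The fallback uses known chemistry only and sets out from 19 together with 13:
- The alkenylzinc addition of step 16 (but-2-yne, HB(C6H11)2, Me2Zn, the same (+)-ligand), applied to the small enal 19, gives (2E,4R,5E,7Z)-8-iodo-3,5,7-trimethylocta-2,5,7-trien-4-ol F2.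
- Palladium-catalysed stannylation (Me3SnSnMe3, Pd(PPh3)4, THF, 60 °C) gives (2E,4R,5E,7Z)-3,5,7-trimethyl-8-(trimethylstannyl)octa-2,5,7-trien-4-ol F3.
- Stille–Liebeskind coupling of F3 with 13 (Pd(PPh3)4, CuO2C(C4H3S), NMP, rt) gives the open-chain hexaenol F4.
- On warming to 40–60 °C without any catalyst, F4 undergoes the thermal 8π closure to the hydroxy cyclooctatriene F5 and then the 6π closure. This gives 24 together with the core diastereomer of 24 F6, from which 24 is separated by preparative HPLC.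

The fallback comes back to the route at 24 and replaces steps 13 to 16.

**Step 16 (alkenylation of the neopentyl aldehyde).** The hindered aldehyde may react slowly, methyl transfer may compete, or the catalyst and substrate may be mismatched. The fallback sets out from 23. A Nozaki–Hiyama–Kishi coupling with (E)-2-iodobut-2-ene (CrCl2, NiCl2 cat., DMSO, rt) is chemoselective for the aldehyde over the ketone but relies on substrate control. It gives 24 together with the C-5 epimer of 24 F7, which is removed by chromatography. The fallback comes back to the route at 24.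

## Further compounds

F1 | step 5 | (5R,6S)-4-{[tert-butyl(dimethyl)silyl]oxy}-3,5-dimethyl-6-[(2E)-4-methylpenta-2,4-dien-2-yl]-5,6-dihydro-2H-pyran-2-one | O=C1O[C@H](/C(C)=C/C(C)=C)[C@@H](C)C(O[Si](C)(C)C(C)(C)C)=C1C
F2 | step 15 | (2E,4R,5E,7Z)-8-iodo-3,5,7-trimethylocta-2,5,7-trien-4-ol | C/C=C(\C)[C@@H](O)/C(C)=C/C(C)=C\I
F3 | step 15 | (2E,4R,5E,7Z)-3,5,7-trimethyl-8-(trimethylstannyl)octa-2,5,7-trien-4-ol | C/C=C(\C)[C@@H](O)/C(C)=C/C(C)=C\[Sn](C)(C)C
F4 | step 15 | open-chain hexaenol, (1S,4S,6R,7S)-7-[(1E,3E,5Z,7Z,9E,11R,12E)-11-hydroxy-2,4,6,8,10,12-hexamethyltetradeca-1,3,5,7,9,12-hexaen-1-yl]-4,6,7-trimethyl-2-oxabicyclo[2.2.1]heptane-3,5-dione | C/C=C(\C)[C@@H](O)/C(C)=C/C(C)=C\C(C)=C/C(C)=C/C(C)=C/[C@]1(C)[C@H]2OC(=O)[C@]1(C)C(=O)[C@@H]2C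
F5 | step 15 | hydroxy cyclooctatriene, the 8π closure product of F4 with the carbinol-bearing group trans to the 8-alkenyl group | C/C=C(\C)[C@@H](O)[C@@]1(C)/C=C(C)\C=C(C)/C=C(C)\[C@@H]1/C(C)=C/[C@]1(C)[C@H]2OC(=O)[C@]1(C)C(=O)[C@@H]2C
F6 | step 15 | core diastereomer of 24, opposite configuration at C-7, C-9, C-16 and C-18 | C/C=C(\C)[C@@H](O)[C@]1(C)[C@H]2C(C)=CC(C)=C[C@@]2(C)[C@H]1/C(C)=C/[C@]1(C)[C@H]2OC(=O)[C@]1(C)C(=O)[C@@H]2C
F7 | step 16 | C-5 epimer of 24 | C/C=C(\C)[C@H](O)[C@@]1(C)[C@@H]2C(C)=CC(C)=C[C@]2(C)[C@@H]1/C(C)=C/[C@]1(C)[C@H]2OC(=O)[C@]1(C)C(=O)[C@@H]2C
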